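**Assumption:** (−)-Epigallocatechin (green-tea isolate) and 5-hydroxyvanillin are taken as purchasable; no other chiral material is used.

## Retrosynthetic overview

1. The whole flavan skeleton (rings A, C and B) and both stereocentres (C2, C3) are bought as (−)-epigallocatechin (1). No ring is built and neither stereocentre is touched. Benzyl bromide (2) masks its five phenols to give 3.
2. The D-ring comes from 5-hydroxyvanillin (4), which already carries the 3-OMe/4,5-di-OH pattern, as its dibenzyl ether 5.
3. Key disconnection: the C3–O–C(=O) ester bond, made by anodic NHC/DMAP-relay dehydrogenative coupling of alcohol 3 with aldehyde 5 to give 6.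
4. Global hydrogenolysis of seven benzyl ethers gives the target 7.

## Route

**Step 1**
Reactants: 1, (−)-epigallocatechin (2R,3R); 2, benzyl bromide
Product: 3, (2R,3R)-5,7-bis(benzyloxy)-2-[3,4,5-tris(benzyloxy)phenyl]chroman-3-ol (5,7,3′,4′,5′-penta-O-benzyl-EGC, free 3-OH)
Conditions: BnBr (5.5 equiv), K2CO3 (6 equiv), degassed DMF, −10 °C → rt, Ar, 24 h
Reagents that add atoms: benzyl bromide (2), BrCc1ccccc1
Why: Williamson O-benzylation; K2CO3 deprotonates only the five phenols and not the C3 alcohol, so the secondary OH stays free, and low temperature with O2 exclusion limits pyrogallol oxidation, C-benzylation and base-induced C2 epimerisation, which is shut off once the 4′-OH is alkylated.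

**Step 2**
Reactants: 4, 5-hydroxyvanillin (3,4-dihydroxy-5-methoxybenzaldehyde); 2, benzyl bromide
Product: 5, 3,4-bis(benzyloxy)-5-methoxybenzaldehyde
Conditions: BnBr (2.3 equiv), K2CO3 (3 equiv), DMF, 60 °C, N2, 4 h
Reagents that add atoms: benzyl bromide (2), BrCc1ccccc1
Why: Williamson ether synthesis on a catechol; the aldehyde is inert to these conditions.

**Step 3 (key step)**
Reactants: 3, penta-O-benzyl-EGC (1.0 equiv); 5, 3,4-bis(benzyloxy)-5-methoxybenzaldehyde (1.5 equiv)
Product: 6, (2R,3R)-5,7-bis(benzyloxy)-2-[3,4,5-tris(benzyloxy)phenyl]chroman-3-yl 3,4-bis(benzyloxy)-5-methoxybenzoate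
Conditions: 1,4-dimethyl-1,2,4-triazolium iodide (20 mol %), DMAP (30 mol %), DBU (0.5 equiv), nBu4NBF4 (0.1 M), MeCN/THF 3:1, 4 Å MS, undivided cell, graphite(+)/Pt(−), E(anode) = 0.0 V vs Ag/AgCl, ca. 3 F/mol of 3, rt, Ar
Reagents that add atoms: none (net loss of H2 from 3 + 5)
Why: Proposed new method: anodic NHC/DMAP-relay dehydrogenative esterification used as a near-equimolar fragment coupling of a hindered secondary alcohol. The achiral triazolylidene (azolium + DBU) adds to aldehyde 5 to give a Breslow intermediate, which is oxidised at the carbon anode (about −0.9 V vs SCE, more than 1 V below any benzyl aryl ether, DMAP or DBU) to the acyl azolium. DMAP intercepts this as the N-acylpyridinium, which acylates the axial C3–OH of 3 as in DMAP-catalysed acid-chloride couplings of this alcohol class, while DBU-H+ is reduced to H2 at Pt so base is only catalytic. Only the acyl–O bond is formed and neither the C3–O nor the C2–H bond is broken, so (2R,3R) is retained. The closest known reaction type is NHC-catalysed anodic oxidative esterification of aldehydes with simple primary alcohols (and NHC/quinone oxidative esterification); new here are the DMAP acyl relay under electrolysis and the flavan-3-ol/galloyl-aldehyde substrate class.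

**Step 4**
Reactants: 6, hepta-O-benzyl ester
Product: 7, (−)-epigallocatechin 3-(3-methyl-gallate), (2R,3R)
Conditions: H2 (1 atm), 20 % Pd(OH)2/C, THF/MeOH 1:1, rt; filter under N2; Sephadex LH-20 (MeOH)
Reagents that add atoms: none
Why: Heterogeneous hydrogenolysis of the seven benzyl aryl ethers, the standard end-game for perbenzylated catechin gallates; the alkyl benzoate, aryl methyl ether and C2–O1 bond survive at 1 atm and no stereocentre is involved.

## Compound list

1 | (−)-Epigallocatechin, (2R,3R) | O[C@@H]1Cc2c(O)cc(O)cc2O[C@@H]1c1cc(O)c(O)c(O)c1 | starting material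
2 | Benzyl bromide | BrCc1ccccc1 | starting material
3 | (2R,3R)-5,7-Bis(benzyloxy)-2-[3,4,5-tris(benzyloxy)phenyl]chroman-3-ol | O[C@@H]1Cc2c(OCc3ccccc3)cc(OCc3ccccc3)cc2O[C@@H]1c1cc(OCc2ccccc2)c(OCc2ccccc2)c(OCc2ccccc2)c1 | intermediate
4 | 5-Hydroxyvanillin (3,4-dihydroxy-5-methoxybenzaldehyde) | COc1cc(C=O)cc(O)c1O | starting material
5 | 3,4-Bis(benzyloxy)-5-methoxybenzaldehyde | COc1cc(C=O)cc(OCc2ccccc2)c1OCc1ccccc1 | intermediate
6 | (2R,3R)-5,7-Bis(benzyloxy)-2-[3,4,5-tris(benzyloxy)phenyl]chroman-3-yl 3,4-bis(benzyloxy)-5-methoxybenzoate | COc1cc(C(=O)O[C@@H]2Cc3c(OCc4ccccc4)cc(OCc4ccccc4)cc3O[C@@H]2c2cc(OCc3ccccc3)c(OCc3ccccc3)c(OCc3ccccc3)c2)cc(OCc2ccccc2)c1OCc1ccccc1 | intermediate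
7 | (−)-Epigallocatechin 3-(3-methyl-gallate), (2R,3R) | COc1cc(C(=O)O[C@@H]2Cc3c(O)cc(O)cc3O[C@@H]2c2cc(O)c(O)c(O)c2)cc(O)c1O | target

## Summary

Total steps: 4. Longest linear sequence: 3 (1 → 3 → 6 → 7).

Steps most likely to fail, with fallbacks:

1. **Step 3 (proposed new anodic NHC/DMAP coupling).** Risks are slow Breslow formation from the electron-rich aldehyde, slow acyl transfer to the hindered 3-OH, and acyl azolium hydrolysis. Fallback (known chemistry): Pinnick oxidation of 5 (NaClO2, NaH2PO4, 2-methyl-2-butene) to 3,4-bis(benzyloxy)-5-methoxybenzoic acid, then Steglich coupling (EDC·HCl, DMAP, CH2Cl2) or the acid chloride with DMAP/pyridine and 3 to give 6. This adds one step.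
2. **Step 1 (penta-O-benzylation of the base- and air-sensitive EGC).** Risks are C-benzylation at C6/C8, oxidation and partial C2 epimerisation. Fallback: leave EGC unprotected and acylate it directly at the 3-OH with 3,4-bis(benzyloxy)-5-methoxybenzoyl chloride in THF/TFA, using the known preference of acyl chlorides for the aliphatic 3-OH of catechins under acidic conditions. Only two benzyl ethers then need hydrogenolysis.
3. **Step 4 (sevenfold hydrogenolysis and isolation of an oxidation-prone polyphenol).** Risks are incomplete debenzylation, benzylic C2–O1 cleavage and air oxidation on work-up. Fallback: run the sequence in an all-silyl series (TBSCl/imidazole on 1 and on 4, same coupling) and finish with global desilylation using HF·pyridine in THF, which avoids Pd/H2.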